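The numbers were drawn at random within sensible limits.

A small charge of 0.059 M starting complex meets 0.0885 M incoming ligand, 1.50 equivalents, in two runs that differ in time.

| flask | starting complex | incoming ligand | time |
|---|---|---|---|
| midnight | 0.059 M | 0.0885 M | 40 h |
| winter | 0.059 M | 0.0885 M | 52 h |

    starting complex ⇌ dormant form (K1 = 0.28, k1 = 1.9 × 10⁻⁵ /s)
    complex with one exchanged + incoming ligand → leaving ligand + complex with two exchanged (k2 = 2.3 × 10⁻⁵ /M/s)
    complex with two exchanged + incoming ligand → leaving ligand + complex with three exchanged (k3 = 1.6 × 10⁻⁵ /M/s)
    complex with three exchanged + incoming ligand → leaving ligand + complex with four exchanged (k4 = 7.4 × 10⁻⁵ /M/s)
    starting complex + incoming ligand → leaving ligand + complex with one exchanged (k5 = 1.3 × 10⁻⁴ /M/s)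
    starting complex + complex with two exchanged → side product (k6 = 1.3 × 10⁻⁴ /M/s)

- in percentages every species weighs as the starting complex in it: one side product counts as two
- run time (midnight): 40 h

- which of these there is most of at the end, counted by the starting complex in it, midnight (side product / complex with one exchanged / complex with two exchanged / starting complex)
- which of these there is most of at the end, counted by the starting complex in it, winter (side product / complex with one exchanged / complex with two exchanged / starting complex)
- how much there is at the end of the one of these that leads, in percent of the starting complex charged: midnight
- how much there is at the end of the one of these that leads, in percent of the starting complex charged: winter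

Two numbers seem not to fit. With the ligand as charged, the first exchange alone gives the starting complex a half-life of 17 h at midnight, so 40 h should leave 19.1 %, yet I reckon 38.2 % unexchanged, twice that figure. I call this fraction p, counting starting complex and dormant form together and assuming they stay in balance. The dormant form then holds 21.9 % of that pool, which divides the constant of the first exchange, 1.3 × 10⁻⁴ /M/s, by 1.28. The ligand also falls as it is spent, and I take its excess over the charged starting complex as 0.0295 M. The second-order integrated law with both corrections gives that midnight figure, and for winter p is 30.7 %.

I reckon the split with the selectivity factor S, the first exchange's reduced constant over the second's: 4.42. Dividing the two rate laws cancels the ligand, and, neglecting the side product and later exchanges, the fraction of complex with one exchanged is (p^(1/S) − p)/(1 − 1/S). At S = 1, the symmetric case and my zero, this is p ln(1/p), or 36.8 % at midnight. The real S lifts midnight higher, to 54.6 %, and gives winter 59.2 %.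

The forecast names complex with one exchanged for midnight and complex with one exchanged for winter, at 52 % (46 % to 58 %) and 56 % (50 % to 62 %). Its ground: “The second exchange is about six times slower and the side reaction takes little”. My figures stand higher than its central values, inside its ranges.

The flasks give complex with one exchanged at 53.7 % at midnight and complex with one exchanged at 57.9 % in winter. With the second exchange struck out, winter holds 69.3 % of complex with one exchanged. A neighbour of winter charged with 0.035 M incoming ligand ends with 50.5 % starting complex and 14.5 % dormant form, a pool of 65.0 %. The same S turns that pool into 33.2 % of complex with one exchanged, and that neighbour flask holds 32.8 % of it.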